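I began at the late end of the earlier runs, at 40.0 h, and asked how much starting complex each had lost by then.

| flask | starting complex | gas | remark | time |
|---|---|---|---|---|
| dusk | 0.031 M | 0.65 mM (held) | run made earlier |  |
| noon | 0.066 M | 0.65 mM (held) | run made earlier |  |
| blue | 0.016 M | 0.65 mM (held) |  | 2.5 d |
| ochre | 0.060 M | 0.65 mM (held) |  | 2.5 d |

| run | time / h | complex with one exchanged / % | starting complex / % |
|---|---|---|---|
| dusk | 4.00 | 1.3 | 98.4 |
| dusk | 10.0 | 3.2 | 96.7 |
| dusk | 20.0 | 6.1 | 93.2 |
| dusk | 30.0 | 8.2 | 90.0 |
| dusk | 40.0 | 10.8 | 86.6 |
| noon | 4.00 | 0.5 | 99.5 |
| noon | 10.0 | 1.8 | 98.8 |
| noon | 20.0 | 2.7 | 96.5 |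
| noon | 30.0 | 4.0 | 95.1 |
| noon | 40.0 | 5.1 | 93.6 |

(scatter of a reading: 0.3 percentage points)

1. the winner by amount of complex with one exchanged, in percent of the starting complex charged; "neither" if no more than 2 percentage points parts them (blue / ochre / neither)
2. how much complex with one exchanged is there at the end, in percent of the starting complex charged: blue
3. how much complex with one exchanged is there at the end, in percent of the starting complex charged: ochre

- at the start none of the gas is in solution

In concentration, the dusk run lost starting complex at 0.104 mM/h and the noon run at 0.106 mM/h, though the noon charge was about twice the dusk one. The two rates matched, so I took gas delivery as the rate-limiting step and their mean, 0.105 mM/h, as the supply rate: the concentration of starting complex turned per hour, read at these two charges. My first estimate let turned complex simply stay as complex with one exchanged, which gave blue 39.3%.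

But the dusk run's two readings fell 2.6 percentage points short of the charge at 40.0 h, and the noon run's 1.3 points short, so something drained the complex. A step competing for gas predicted a dusk shortfall 4.48 times the noon one. The readings gave about twice, loosely at a scatter of 0.3 points, and a first-order drain predicted 2.12 times, so I took that drain. A shortfall under a linear rise is half the drain constant times share times time, so I read 0.0123 /h.

Integrating supply/charge minus drain times share gave share = supply/(charge × drain) × (1 − exp(−drain × time)). That made blue 27.8% and ochre 7.41%. One doubt stayed open: blue's charge lay below the dusk charge, so the supply rate was being carried beyond the charges read.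

The forecast named blue the winner, with 17.5% for blue and 9% for ochre, holding that “the one-exchanged complex goes on to a second exchange”. My blue stood higher and my ochre lower.

The flask gave blue 25.7% and ochre 7.36%, so blue won, 8.2 points above the forecast's blue.

    starting complex + incoming ligand ⇌ leaving ligand + complex with one exchanged (K = 1050, k = 10.7 /M/min)
    complex with one exchanged + incoming ligand ⇌ leaving ligand + complex with two exchanged (K = 12.0, k = 4.82 /M/min)
    complex with two exchanged + incoming ligand ⇌ leaving ligand + complex with three exchanged (K = 440, k = 11.8 /M/min)
    gas ⇌ incoming ligand, rate k4*(csat - [incoming ligand]) (kL = 0.00275 /min)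
    complex with one exchanged → over-reaction product (k = 2.15 × 10⁻⁴ /min)

At 2.50 d in blue, complex with one exchanged went into over-reaction product 2.4 times as fast as into complex with two exchanged, counting the forward rate of that second exchange alone. Blue had lost 38.0% of its starting complex by then, against 39.3% from the supply rate.

For the same blue flask read at 40 h, the supply rate and drain gave 20.7% of complex with one exchanged. The computed flask held 19.3%.

(All runs come from a simulation for an exercise; the scatter is artificial.)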